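**Plan**

- Retrosynthesis: the C8–O acyl bond (p-coumaroyl ester) is cut first; then the ten-membered ring is reconnected across C5–C10 (germacrane numbering: ring C1–C10, OH on C6, isopropyl on C7, ester oxygen on C8).
- Feature used: the E alkenes C1=C10 and C4=C5 form a 1,5-diene whose inner carbons C5 and C10 face each other across the ring. A C5–C10 bond therefore turns the cyclodecadiene into a decalin (ring A = C1–C5, C10; ring B = C5–C10) carrying a C4=C5 alkene and a leaving group on C1, and a borate on C4 breaks that bond again.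
- The decalin is cut in ring B at C7=C8 (aldol condensation) and C5–C6 (alkenyl triflate plus isovaleraldehyde); ring A comes from 2-methylcyclohexane-1,3-dione, allyl bromide and MeI.
- Forward order: ring A (bought), ring B (steps 6 to 10), adjustment of C1, C6, C7 and C8 on the bicycle, opening of the shared bond to the ten-membered ring (step 16), then the ester.
- Stereochemistry: C10 from yeast desymmetrisation of the prochiral dione; C1, C6, C7 and C8 by reagent approach to the face opposite the angular C10 methyl; both E alkenes from the antiperiplanar fragmentation.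

Key step: step 16

Remark 1: bicyclic compounds are numbered as eudesmanes and ten-membered rings as germacranes (C14 = methyl on C10, C15 = methyl on C4, isopropyl on C7); β is the face of the C10 methyl group.

Remark 2 (assumption): the yeast reduction of dione 3 is taken to follow its established course, giving the (2S,3S)-ketol as the major product. Its carbinol centre has the wrong configuration for the fragmentation, so it serves only as a temporary handle and is re-set in steps 8 and 11.

**Route**

Step 1
Reactants: 1 2-methylcyclohexane-1,3-dione; 2 allyl bromide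
Product: 3 2-allyl-2-methylcyclohexane-1,3-dione
Conditions: NaOH (1 M aq), rt
Reagents that add atoms: none
Why: Alkylation of the doubly stabilised enolate of a cyclic 1,3-dione with an allylic halide in aqueous base, which reacts at carbon; the product is achiral with a prochiral quaternary carbon.

Step 2
Reactants: 3 2-allyl-2-methylcyclohexane-1,3-dione
Product: 4 (2S,3S)-2-allyl-3-hydroxy-2-methylcyclohexan-1-one
Conditions: baker's yeast (Saccharomyces cerevisiae), sucrose, H2O, 30 °C; chromatography
Reagents that add atoms: none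
Why: Yeast-mediated enantiotopic-group-selective ketone reduction (desymmetrisation of a prochiral 2,2-disubstituted cyclohexane-1,3-dione), precedented for this dione: the dehydrogenase reduces one of the two enantiotopic carbonyl groups from one face, which sets the quaternary carbon (later C10) as S and the carbinol as S (hydroxyl cis to allyl); the minor (2R,3S) diastereomer is removed by chromatography.

Step 3
Reactants: 4 (2S,3S)-2-allyl-3-hydroxy-2-methylcyclohexan-1-one
Product: 5 (2S,3S)-2-allyl-3-(tert-butyldimethylsilyloxy)-2-methylcyclohexan-1-one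
Conditions: TBSCl, imidazole, DMF, 40 °C
Reagents that add atoms: tert-butyldimethylsilyl chloride, CC(C)(C)[Si](C)(C)Cl
Why: Silylation of a secondary alcohol; the ether blocks the hydroxyl during the two enolate steps and prevents retro-aldol opening of the β-ketol.

Step 4
Reactants: 5 (2S,3S)-2-allyl-3-(tert-butyldimethylsilyloxy)-2-methylcyclohexan-1-one
Product: 7 (2S,3S)-2-allyl-3-(tert-butyldimethylsilyloxy)-2,6-dimethylcyclohexan-1-one (both C6 epimers), via lithium enolate 6 (not isolated)
Conditions: LiN(iPr)2, THF, −78 °C; then MeI, −78 to 0 °C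
Reagents that add atoms: iodomethane, CI
Why: Kinetic enolate alkylation: C6 is the only enolisable position (C2 is quaternary), so the methyl group (later C15) enters there; the new stereocentre is not controlled and disappears in step 5.

Step 5
Reactants: 7 (2S,3S)-2-allyl-3-(tert-butyldimethylsilyloxy)-2,6-dimethylcyclohexan-1-one
Product: 9 (5S,6S)-6-allyl-5-(tert-butyldimethylsilyloxy)-2,6-dimethylcyclohex-1-en-1-yl trifluoromethanesulfonate, via potassium enolate 8 (not isolated)
Conditions: KN(SiMe3)2, THF, −78 to 0 °C; then PhNTf2, −78 °C to rt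
Reagents that add atoms: N-phenylbis(trifluoromethanesulfonimide), O=S(=O)(N(c1ccccc1)S(=O)(=O)C(F)(F)F)C(F)(F)F
Why: Enolate O-sulfonylation to an enol triflate: deprotonation is again possible only at C6, so the tetrasubstituted enol triflate (later the C4=C5 alkene with triflate on C5) is the single regioisomer; no stereocentre is formed.

Step 6
Reactants: 9 (5S,6S)-6-allyl-5-(tert-butyldimethylsilyloxy)-2,6-dimethylcyclohex-1-en-1-yl trifluoromethanesulfonate; 10 3-methylbutanal (isovaleraldehyde)
Product: 11 1-[(5S,6R)-6-allyl-5-(tert-butyldimethylsilyloxy)-2,6-dimethylcyclohex-1-en-1-yl]-3-methylbutan-1-ol (both carbinol epimers)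
Conditions: CrCl2 (excess), NiCl2 (cat.), DMF, rt
Reagents that add atoms: none
Why: Nozaki–Hiyama–Kishi coupling: nickel inserts into the alkenyl C–OTf bond, the alkenyl group passes to chromium and adds chemoselectively to the aldehyde, forming the C5–C6 bond without touching the allyl group or the silyl ether; the new carbinol centre is uncontrolled and is removed by oxidation in step 8.

Step 7
Reactants: 11 1-[(5S,6R)-6-allyl-5-(tert-butyldimethylsilyloxy)-2,6-dimethylcyclohex-1-en-1-yl]-3-methylbutan-1-ol
Product: 12 (1S,2R)-2-allyl-3-(1-hydroxy-3-methylbutyl)-2,4-dimethylcyclohex-3-en-1-ol (both side-chain epimers)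
Conditions: TBAF, THF, rt to 50 °C
Reagents that add atoms: none
Why: Fluoride-induced desilylation driven by Si–F bond formation; the ring hydroxyl is freed here so that it can be oxidised together with the allylic alcohol.

Step 8
Reactants: 12 (1S,2R)-2-allyl-3-(1-hydroxy-3-methylbutyl)-2,4-dimethylcyclohex-3-en-1-ol
Product: 13 (2R)-2-allyl-2,4-dimethyl-3-(3-methylbutanoyl)cyclohex-3-en-1-one
Conditions: Dess–Martin periodinane, CH2Cl2, 0 °C to rt
Reagents that add atoms: none
Why: Dess–Martin oxidation of both secondary alcohols to ketones under neutral conditions, which erases the two unwanted carbinol centres and leaves C10 as the only stereocentre.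

Step 9
Reactants: 13 (2R)-2-allyl-2,4-dimethyl-3-(3-methylbutanoyl)cyclohex-3-en-1-one
Product: 14 2-[(1R)-1,3-dimethyl-2-(3-methylbutanoyl)-6-oxocyclohex-2-en-1-yl]acetaldehyde
Conditions: OsO4 (cat.), NaIO4, 2,6-lutidine, dioxane/H2O, rt
Reagents that add atoms: osmium tetroxide (oxygen carrier), O=[Os](=O)(=O)=O; sodium periodate, [Na+].[O-]I(=O)(=O)=O; water, O
Why: Lemieux–Johnson oxidative cleavage: OsO4 dihydroxylates the monosubstituted alkene far faster than the hindered, electron-poor tetrasubstituted enone alkene and periodate cleaves the diol to the aldehyde; no stereocentre is formed.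

Step 10
Reactants: 14 2-[(1R)-1,3-dimethyl-2-(3-methylbutanoyl)-6-oxocyclohex-2-en-1-yl]acetaldehyde
Product: 16 (10R)-eudesma-4,7-diene-1,6-dione, via aldol adduct 15 (not isolated)
Conditions: KOH, MeOH, 0 °C to rt
Reagents that add atoms: none
Why: Intramolecular aldol condensation (Robinson-type closure of a 1,5-keto aldehyde): the enone ketone can enolise only towards C7, which adds to the aldehyde carbon C8 to close six-membered ring B, and E1cB loss of water gives the cross-conjugated dienone, whereas the other conceivable aldol adducts are bridged, cannot dehydrate and revert; the two centres of 15 are lost again.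

Step 11
Reactants: 16 (10R)-eudesma-4,7-diene-1,6-dione
Product: 17 (1R,10R)-1β-hydroxyeudesma-4,7-dien-6-one
Conditions: NaBH4 (0.3 equiv), EtOH, −20 °C
Reagents that add atoms: none
Why: Chemoselective borohydride reduction of the saturated C1 ketone beside the hindered cross-conjugated dienone (as in the selective reduction of the Wieland–Miescher ketone); hydride enters axially from the α face, opposite the pseudoaxial C10 methyl, and gives the equatorial 1β-alcohol.

Step 12
Reactants: 17 (1R,10R)-1β-hydroxyeudesma-4,7-dien-6-one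
Product: 18 (1R,10R)-1β-(methanesulfonyloxy)eudesma-4,7-dien-6-one
Conditions: MsCl, Et3N, CH2Cl2, 0 °C
Reagents that add atoms: methanesulfonyl chloride, CS(=O)(=O)Cl
Why: Mesylation of a secondary alcohol (via the sulfene from MsCl and Et3N) with retention at C1; the neopentyl, equatorial mesylate is inert to the following reduction, silylation and hydroboration, and installing it now leaves no second free hydroxyl to compete later.

Step 13
Reactants: 18 (1R,10R)-1β-(methanesulfonyloxy)eudesma-4,7-dien-6-one
Product: 19 1β-(methanesulfonyloxy)eudesma-4,7-dien-6β-ol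
Conditions: NaBH4, CeCl3·7H2O, MeOH, −78 to −20 °C
Reagents that add atoms: none
Why: Luche 1,2-reduction of the dienone: the cerium-activated carbonyl is attacked from the α face, away from the pseudoaxial C10 methyl that shields the β face of C6, which gives the 6β (pseudoaxial) bis-allylic alcohol.

Step 14
Reactants: 19 1β-(methanesulfonyloxy)eudesma-4,7-dien-6β-ol
Product: 20 1β-(methanesulfonyloxy)-6β-(triethylsilyloxy)eudesma-4,7-diene
Conditions: TESOTf, 2,6-lutidine, CH2Cl2, −78 °C
Reagents that add atoms: triethylsilyl trifluoromethanesulfonate, CC[Si](CC)(CC)OS(=O)(=O)C(F)(F)F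
Why: Silylation of a hindered secondary alcohol with a silyl triflate and a hindered base, conditions that spare the ionisable bis-allylic alcohol; the triethylsilyl ether survives borane and methoxide and is removed at the end together with the phenolic silyl ether.

Step 15
Reactants: 20 1β-(methanesulfonyloxy)-6β-(triethylsilyloxy)eudesma-4,7-diene
Product: 22 1β-(methanesulfonyloxy)-6β-(triethylsilyloxy)eudesm-4-en-8α-ol (7β-isopropyl), via C8 borabicyclononyl adduct 21 (not isolated)
Conditions: 9-BBN, THF, 65 °C; then NaOH (aq), H2O2, 0 °C to rt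
Reagents that add atoms: hydrogen peroxide, OO
Why: Hydroboration–oxidation with a dialkylborane that does not add to tetrasubstituted alkenes: 9-BBN reacts only at the trisubstituted C7=C8 bond, boron going to the less substituted C8 (also the carbon remote from the allylic C6 oxygen) and adding syn with hydrogen from the α face opposite the C10 methyl and the 6β-silyloxy group, so that oxidation with retention gives the 8α-alcohol and the 7β-isopropyl group (7α-H).

Step 16
Reactants: 22 1β-(methanesulfonyloxy)-6β-(triethylsilyloxy)eudesm-4-en-8α-ol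
Product: 24 (1(10)E,4E)-6-(triethylsilyloxy)germacra-1(10),4-dien-8-ol, via C4 borane 23 (not isolated)
Conditions: BH3·THF (5 equiv), THF, 0 °C to rt; then NaOMe, MeOH, rt
Reagents that add atoms: none
Why: Borane adds syn across the tetrasubstituted C4=C5 bond from the α face, boron on C4 and hydrogen on C5, which gives trans-fused decalin 23 with an equatorial C4–B bond. Methoxide turns the borane into a borate in which the C4–B bond, the C5–C10 ring-fusion bond and the equatorial C1–OMs bond are mutually antiperiplanar, so the C–B electron pair forms C4=C5, the C5–C10 pair forms C1=C10 and mesylate leaves in one concerted step. The closest known reaction type is the Grob-type seven-centre boronate fragmentation of decalin mesylates to cyclodeca-1,5-dienes. No ring is closed: the ten-membered ring appears when the bond shared by the two six-membered rings is cleaved. No stereocentre is created in the product (the transient centres C4 and C5 of 23 vanish again), and both alkenes are E because C3/C6 and C9/C2 are anti across the breaking bonds. The step needs boron on C4, α-facial addition and an equatorial mesylate: quaternary C10 and the allylic C6 oxygen disfavour boron on C5, the angular methyl and the 6β-silyloxy group block the β face, the 1β-mesylate was fixed in step 11, and the free C8 hydroxyl is only converted to a borate ester that methanolysis returns.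

Step 17
Reactants: 25 p-coumaric acid
Product: 27 (E)-4-(tert-butyldimethylsilyloxy)cinnamic acid, via silyl ester 26 (not isolated)
Conditions: TBSCl (2.2 equiv), imidazole, DMF, rt; then AcOH, THF, H2O, rt
Reagents that add atoms: tert-butyldimethylsilyl chloride, CC(C)(C)[Si](C)(C)Cl
Why: Silylation of phenol and carboxylic acid followed by selective hydrolysis of the much more labile silyl ester; the phenol is masked so that only the carboxyl group is activated in step 18.

Step 18
Reactants: 24 (1(10)E,4E)-6-(triethylsilyloxy)germacra-1(10),4-dien-8-ol; 27 (E)-4-(tert-butyldimethylsilyloxy)cinnamic acid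
Product: 28 (1(10)E,4E)-6-(triethylsilyloxy)germacra-1(10),4-dien-8-yl (E)-4-(tert-butyldimethylsilyloxy)cinnamate
Conditions: EDC·HCl, DMAP, CH2Cl2, rt
Reagents that add atoms: none
Why: Steglich esterification (carbodiimide activation, DMAP acyl transfer) of the only free hydroxyl, C8–OH, under neutral conditions that spare the acid-sensitive cyclodecadiene; no stereocentre is touched.

Step 19
Reactants: 28 (1(10)E,4E)-6-(triethylsilyloxy)germacra-1(10),4-dien-8-yl (E)-4-(tert-butyldimethylsilyloxy)cinnamate
Product: 29 (1(10)E,4E,6S,7S,8S)-6-hydroxygermacra-1(10),4-dien-8-yl (E)-4-hydroxycinnamate (CNP0178839.1)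
Conditions: TBAF, AcOH, THF, 0 °C to rt
Reagents that add atoms: none
Why: Fluoride desilylation buffered with acetic acid cleaves the phenolic and the allylic silyl ether in one operation, and the buffer suppresses ester cleavage and acyl migration from O8 to O6; no stereocentre is touched.

**Compound list**

1 | 2-methylcyclohexane-1,3-dione | CC1C(=O)CCCC1=O | starting material
2 | allyl bromide (3-bromoprop-1-ene) | C=CCBr | starting material
3 | 2-allyl-2-methylcyclohexane-1,3-dione | C=CCC1(C)C(=O)CCCC1=O | intermediate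
4 | (2S,3S)-2-allyl-3-hydroxy-2-methylcyclohexan-1-one | C=CC[C@]1(C)C(=O)CCC[C@@H]1O | intermediate
5 | (2S,3S)-2-allyl-3-(tert-butyldimethylsilyloxy)-2-methylcyclohexan-1-one | C=CC[C@]1(C)C(=O)CCC[C@@H]1O[Si](C)(C)C(C)(C)C | intermediate
6 | lithium enolate of 5 (lithium (5S,6S)-6-allyl-5-(tert-butyldimethylsilyloxy)-6-methylcyclohex-1-en-1-olate) | C=CC[C@]1(C)C(O[Li])=CCC[C@@H]1O[Si](C)(C)C(C)(C)C | intermediate (not isolated)
7 | (2S,3S)-2-allyl-3-(tert-butyldimethylsilyloxy)-2,6-dimethylcyclohexan-1-one, both C6 epimers | C=CC[C@]1(C)C(=O)C(C)CC[C@@H]1O[Si](C)(C)C(C)(C)C | intermediate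
8 | potassium enolate of 7 (potassium (5S,6S)-6-allyl-5-(tert-butyldimethylsilyloxy)-2,6-dimethylcyclohex-1-en-1-olate) | C=CC[C@]1(C)C(O[K])=C(C)CC[C@@H]1O[Si](C)(C)C(C)(C)C | intermediate (not isolated)
9 | (5S,6S)-6-allyl-5-(tert-butyldimethylsilyloxy)-2,6-dimethylcyclohex-1-en-1-yl trifluoromethanesulfonate | C=CC[C@]1(C)C(OS(=O)(=O)C(F)(F)F)=C(C)CC[C@@H]1O[Si](C)(C)C(C)(C)C | intermediate
10 | 3-methylbutanal (isovaleraldehyde) | CC(C)CC=O | starting material
11 | 1-[(5S,6R)-6-allyl-5-(tert-butyldimethylsilyloxy)-2,6-dimethylcyclohex-1-en-1-yl]-3-methylbutan-1-ol, both carbinol epimers | C=CC[C@]1(C)C(C(O)CC(C)C)=C(C)CC[C@@H]1O[Si](C)(C)C(C)(C)C | intermediate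
12 | (1S,2R)-2-allyl-3-(1-hydroxy-3-methylbutyl)-2,4-dimethylcyclohex-3-en-1-ol, both side-chain epimers | C=CC[C@]1(C)C(C(O)CC(C)C)=C(C)CC[C@@H]1O | intermediate
13 | (2R)-2-allyl-2,4-dimethyl-3-(3-methylbutanoyl)cyclohex-3-en-1-one | C=CC[C@]1(C)C(C(=O)CC(C)C)=C(C)CCC1=O | intermediate
14 | 2-[(1R)-1,3-dimethyl-2-(3-methylbutanoyl)-6-oxocyclohex-2-en-1-yl]acetaldehyde | O=CC[C@]1(C)C(C(=O)CC(C)C)=C(C)CCC1=O | intermediate
15 | (10R)-8-hydroxyeudesm-4-ene-1,6-dione (aldol adduct, C7 and C8 undefined) | CC1=C2C(=O)C(C(C)C)C(O)C[C@@]2(C)C(=O)CC1 | intermediate (not isolated)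
16 | (10R)-eudesma-4,7-diene-1,6-dione | CC1=C2C(=O)C(C(C)C)=CC[C@@]2(C)C(=O)CC1 | intermediate
17 | (1R,10R)-1β-hydroxyeudesma-4,7-dien-6-one | CC1=C2C(=O)C(C(C)C)=CC[C@@]2(C)[C@H](O)CC1 | intermediate
18 | (1R,10R)-1β-(methanesulfonyloxy)eudesma-4,7-dien-6-one | CC1=C2C(=O)C(C(C)C)=CC[C@@]2(C)[C@H](OS(C)(=O)=O)CC1 | intermediate
19 | 1β-(methanesulfonyloxy)eudesma-4,7-dien-6β-ol | CC1=C2[C@H](O)C(C(C)C)=CC[C@@]2(C)[C@H](OS(C)(=O)=O)CC1 | intermediate
20 | 1β-(methanesulfonyloxy)-6β-(triethylsilyloxy)eudesma-4,7-diene | CC1=C2[C@H](O[Si](CC)(CC)CC)C(C(C)C)=CC[C@@]2(C)[C@H](OS(C)(=O)=O)CC1 | intermediate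
21 | 8α-(9-borabicyclo[3.3.1]nonan-9-yl)-1β-(methanesulfonyloxy)-6β-(triethylsilyloxy)eudesm-4-ene (7β-isopropyl) | CC1=C2[C@H](O[Si](CC)(CC)CC)[C@H](C(C)C)[C@@H](B3C4CCCC3CCC4)C[C@@]2(C)[C@H](OS(C)(=O)=O)CC1 | intermediate (not isolated)
22 | 1β-(methanesulfonyloxy)-6β-(triethylsilyloxy)eudesm-4-en-8α-ol (7β-isopropyl, 7α-H) | CC1=C2[C@H](O[Si](CC)(CC)CC)[C@H](C(C)C)[C@@H](O)C[C@@]2(C)[C@H](OS(C)(=O)=O)CC1 | intermediate
23 | 4α-boranyl-4β-methyl-5α-H trans-decalin derived from 22 (C8 oxygen carried as O–BH2) | C[C@]1([BH2])[C@@H]2[C@H](O[Si](CC)(CC)CC)[C@H](C(C)C)[C@@H](O[BH2])C[C@@]2(C)[C@H](OS(C)(=O)=O)CC1 | intermediate (not isolated)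
24 | (1(10)E,4E)-6-(triethylsilyloxy)germacra-1(10),4-dien-8-ol (C6, C7, C8 as in 29) | C/C1=C\[C@H](O[Si](CC)(CC)CC)[C@H](C(C)C)[C@@H](O)C/C(C)=C/CC1 | intermediate
25 | p-coumaric acid ((E)-4-hydroxycinnamic acid) | OC(=O)/C=C/c1ccc(O)cc1 | starting material
26 | tert-butyldimethylsilyl (E)-4-(tert-butyldimethylsilyloxy)cinnamate | CC(C)(C)[Si](C)(C)OC(=O)/C=C/c1ccc(O[Si](C)(C)C(C)(C)C)cc1 | intermediate (not isolated)
27 | (E)-4-(tert-butyldimethylsilyloxy)cinnamic acid | OC(=O)/C=C/c1ccc(O[Si](C)(C)C(C)(C)C)cc1 | intermediate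
28 | (1(10)E,4E)-6-(triethylsilyloxy)germacra-1(10),4-dien-8-yl (E)-4-(tert-butyldimethylsilyloxy)cinnamate | C/C1=C\[C@H](O[Si](CC)(CC)CC)[C@H](C(C)C)[C@@H](OC(=O)/C=C/c2ccc(O[Si](C)(C)C(C)(C)C)cc2)C/C(C)=C/CC1 | intermediate
29 | (1(10)E,4E,6S,7S,8S)-6-hydroxygermacra-1(10),4-dien-8-yl (E)-4-hydroxycinnamate (CNP0178839.1) | C/C1=C\[C@H](O)[C@H](C(C)C)[C@@H](OC(=O)/C=C/c2ccc(O)cc2)C/C(C)=C/CC1 | target

**Step count and risks**

Total step count: 19. Longest linear sequence: 18 steps (1 to 29 through steps 1–16, 18 and 19; step 17 prepares acid 27).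

Most likely to fail, first: step 16. Borane may add too slowly to the tetrasubstituted C4=C5 bond beside the bulky axial silyl ether, or may place boron on C5, after which methoxide causes 1,3-elimination or protodeboronation instead of ring opening. The fallback sets out from 22 and fragments the unprotected diol. The triethylsilyl group is removed first (HF·pyridine, pyridine, THF, 0 °C) to give 1β-(methanesulfonyloxy)eudesm-4-ene-6β,8α-diol F1, whose alkene is less shielded and whose hydroxyls pass through as borate esters. The same borane–methoxide sequence should then give (1(10)E,4E)-germacra-1(10),4-diene-6,8-diol F2. The less hindered C8 hydroxyl is acylated selectively with acid 27 (2,4,6-trichlorobenzoyl chloride, Et3N, then DMAP, toluene, 0 °C) to give (1(10)E,4E)-6-hydroxygermacra-1(10),4-dien-8-yl (E)-4-(tert-butyldimethylsilyloxy)cinnamate F3. Desilylation of the phenol (TBAF, AcOH, THF) comes back to the route at 29.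

Second: step 15. The bulky borane may add too slowly to the hindered trisubstituted alkene, and a smaller borane would no longer distinguish it from the C4=C5 bond, whose borane would fragment during the alkaline oxidation. The fallback sets out from 20 and asks for no selectivity. Excess BH3·THF hydroborates both alkenes to the 4α,8α-bis(boranyl) adduct F4. NaOMe in MeOH fragments the C4 borate while the C8 borane is carried on as dimethyl [(1(10)E,4E)-6-(triethylsilyloxy)germacra-1(10),4-dien-8-yl]boronate F5. NaOH/H2O2 in the same flask oxidises the C8–B bond with retention, and the route is rejoined at 24.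

Third: step 6. Oxidative addition and transfer to chromium may stall at the tetrasubstituted triflate flanked by a quaternary carbon, so that the triflate is reduced or recovered instead of coupled. The fallback sets out from 9 and builds the C5–C6 bond by carbonylation. Methoxycarbonylation (Pd(OAc)2, PPh3, CO 1 atm, MeOH, Et3N, DMF, 60 °C) gives methyl (5S,6R)-6-allyl-5-(tert-butyldimethylsilyloxy)-2,6-dimethylcyclohex-1-ene-1-carboxylate F6. Reduction with iBu2AlH (toluene, −78 °C) gives [(5S,6R)-6-allyl-5-(tert-butyldimethylsilyloxy)-2,6-dimethylcyclohex-1-en-1-yl]methanol F7. Oxidation with MnO2 (CH2Cl2, rt) gives (5S,6R)-6-allyl-5-(tert-butyldimethylsilyloxy)-2,6-dimethylcyclohex-1-ene-1-carbaldehyde F8. Addition of isobutylmagnesium bromide (THF, −78 °C) gives alcohol 11, where the route is rejoined.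

**Further compounds**

F1 | step 16 | 1β-(methanesulfonyloxy)eudesm-4-ene-6β,8α-diol | CC1=C2[C@H](O)[C@H](C(C)C)[C@@H](O)C[C@@]2(C)[C@H](OS(C)(=O)=O)CC1
F2 | step 16 | (1(10)E,4E)-germacra-1(10),4-diene-6,8-diol (C6, C7, C8 as in 29) | C/C1=C\[C@H](O)[C@H](C(C)C)[C@@H](O)C/C(C)=C/CC1
F3 | step 16 | (1(10)E,4E)-6-hydroxygermacra-1(10),4-dien-8-yl (E)-4-(tert-butyldimethylsilyloxy)cinnamate | C/C1=C\[C@H](O)[C@H](C(C)C)[C@@H](OC(=O)/C=C/c2ccc(O[Si](C)(C)C(C)(C)C)cc2)C/C(C)=C/CC1
F4 | step 15 | 4α,8α-bis(boranyl)-1β-(methanesulfonyloxy)-6β-(triethylsilyloxy)eudesmane (5α-H, 7β-isopropyl) | C[C@]1([BH2])[C@@H]2[C@H](O[Si](CC)(CC)CC)[C@H](C(C)C)[C@@H]([BH2])C[C@@]2(C)[C@H](OS(C)(=O)=O)CC1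
F5 | step 15 | dimethyl [(1(10)E,4E)-6-(triethylsilyloxy)germacra-1(10),4-dien-8-yl]boronate | C/C1=C\[C@H](O[Si](CC)(CC)CC)[C@H](C(C)C)[C@@H](B(OC)OC)C/C(C)=C/CC1
F6 | step 6 | methyl (5S,6R)-6-allyl-5-(tert-butyldimethylsilyloxy)-2,6-dimethylcyclohex-1-ene-1-carboxylate | C=CC[C@]1(C)C(C(=O)OC)=C(C)CC[C@@H]1O[Si](C)(C)C(C)(C)C
F7 | step 6 | [(5S,6R)-6-allyl-5-(tert-butyldimethylsilyloxy)-2,6-dimethylcyclohex-1-en-1-yl]methanol | C=CC[C@]1(C)C(CO)=C(C)CC[C@@H]1O[Si](C)(C)C(C)(C)C
F8 | step 6 | (5S,6R)-6-allyl-5-(tert-butyldimethylsilyloxy)-2,6-dimethylcyclohex-1-ene-1-carbaldehyde | C=CC[C@]1(C)C(C=O)=C(C)CC[C@@H]1O[Si](C)(C)C(C)(C)C
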